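Decide first whose clock this flask keeps: Ana and Ben dispute exactly that.

| flask | Sbt | Rgt | remark | time |
|---|---|---|---|---|
| Wednesday's | 2 M | 1.3 equiv | run made earlier |  |
| Sunday's | 1 M | 0.95 equiv | run made earlier |  |
| flask | 2.0 M | 0.950 equiv |  | 4.0 min |

| run | time / min | Imd / % |
|---|---|---|
| Wednesday's | 0.167 | 24.6 |
| Wednesday's | 0.250 | 25.3 |
| Wednesday's | 0.833 | 24.2 |
| Wednesday's | 2.50 | 20.6 |
| Sunday's | 0.167 | 17.4 |
| Sunday's | 0.250 | 20.0 |
| Sunday's | 0.833 | 22.1 |
| Sunday's | 2.50 | 20.7 |

(readings scatter by 0.5 percentage points)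

1. the best time, 4.0 min at the latest, for Imd
2. the amount of Imd, in percent of the Sbt charged, at that time
3. earliest time at which at least nineteen twentieths of that best amount are there, in min
4. latest time at which they still are, in min



The flask has Sunday's 0.95 equiv of Rgt but twice Sunday's Sbt. Ana, who wrote the forecast, runs the additions on half of Sunday's clock but keeps a loss of Imd fixed per minute, about 0.08 min⁻¹ in both runs. Ben supposes that each step, the loss included, needs two molecules to meet. At equal equivalents the percentages then follow concentration times time, so the whole of Sunday's curve moves by one clock factor f, Sunday's Sbt concentration over the flask's: 0.500.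

His evidence is the fall of Imd between the last two readings of each run. As read, Sunday's run, at 1 M, loses 0.0393 min⁻¹, and Wednesday's run, at 2 M, loses 0.0966 min⁻¹, faster than Sunday's. Wednesday's run also has more Rgt, however, and each reading scatters by 0.5 percentage points.

Ben therefore moves Sunday's top reading, 22.1%, unchanged in height, to 0.416 min. Sunday's readings on either side of it, 20.0% and 20.7%, lie below the asked share of it, so his window opens after 0.125 min and shuts before 1.25 min.

Ana's forecast is 24% at 0.5 min, with a window from 0.27 min to 1.2 min: “The peak rises to about 24% because less decay has occurred by then.”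

The flask gives 22.4% at 0.384 min, with a window from 0.191 min to 0.845 min. Ana's height stands within the tolerance, but her three times are late. Divided by f, the flask's peak falls at 0.767 min on Sunday's clock.

    Rgt + Imd2 → Imd3 + Lvg (k = 0.0930 M⁻¹ s⁻¹)
    Sbt + Rgt → Imd2 + Lvg (k = 0.0510 M⁻¹ s⁻¹)
    Sbt + Imd → Sbt.Imd (k = 0.00490 M⁻¹ s⁻¹)
    Sbt + Rgt → Imd + Lvg (k = 0.0380 M⁻¹ s⁻¹)
    Rgt + Imd → Imd3 + Lvg (k = 0.0240 M⁻¹ s⁻¹)

The neighbour flask is this flask left until 6.0 min. By f, Sunday's last reading stands at 1.25 min in it and the loss becomes 0.0785 min⁻¹, which puts Imd at 14.3% at the end. Ana's fixed rate has its region here: with Rgt at 0% by 2.00 min, the fall of Imd in this flask is close to pseudo-first-order, 0.125 min⁻¹ from 2.00 min to 4.00 min and 0.106 min⁻¹ after it. The neighbour flask ends at 11.3% Imd.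

(The readings were computed for an exercise.)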